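**Plan**
- Ring A (the N-methoxy-4-pyridone) is traced back to a 4-pyranone, with N1 exchanged for the ring oxygen in the last step. The C8 stereocentre is traced back to a C7=C8 enol ether.
- Ring B (the carbocycle) is then cut at C4a–C5 and C7–C8. C8–C8a–C4a is the α'-carbon/carbonyl/α-carbon array of an open 1,3,5-triketone (C8 an α-methoxy methylene, C4a a doubly activated methylene). C5–C6–C7 is the β-carbon/α-carbon/formyl carbon of (E)-undec-2-enal.
- Forward: the triketone is assembled in two steps. One operation then closes ring B (Michael addition, aldol condensation) and the pyranone ring (cyclodehydration). Hydrogenation and O-to-N exchange finish the route.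
- Stereochemistry: C5 (S) comes from the chiral amine catalyst in the Michael event. C8 (R) comes from hydrogenation of the enol ether anti to the C5 octyl group.

Key step: step 3

Remark: carbon labels C2–C8a follow the quinolin-4-one numbering of the target and are used for the corresponding atoms of every precursor; the target is read as (5S,8R), with the C5 octyl and C8 methoxy groups cis on ring B.

**Step 1**
Reactants: 1 methoxyacetone
Product: 3 3-methoxypentane-2,4-dione, via difluoroboron chelate 2 (not isolated)
Conditions: Ac2O, BF3·2AcOH, 0 °C → rt; then aq NaOAc, reflux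
Reagents that add atoms: acetic anhydride, CC(=O)OC(C)=O
Why: BF3-mediated C-acetylation of a ketone through its more substituted enol (acid-promoted β-diketone synthesis), driven by trapping of the product as chelate 2, which aqueous acetate hydrolyses; no stereocentre is formed.

**Step 2**
Reactants: 3 3-methoxypentane-2,4-dione; 4 N,2-dimethoxy-N-methylacetamide
Product: 6 1,5-dimethoxyheptane-2,4,6-trione, via dilithium dianion 5 (not isolated)
Conditions: LiN(i-Pr)2 (commercial solution, 2.2 equiv), THF, −78 → 0 °C; then 4, −78 → 0 °C; cold aq HCl to pH 4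
Reagents that add atoms: none
Why: acylation of a β-diketone 1,3-dianion at its terminal carbon (the later C4a; the two methyl groups of 3 are equivalent) by an N-methoxy-N-methyl amide, whose chelated tetrahedral adduct should release the 1,3,5-triketone only on work-up, so that over-addition is avoided; no stereocentre is formed.

**Step 3**
Reactants: 6 1,5-dimethoxyheptane-2,4,6-trione; 7 (E)-undec-2-enal
Product: 10 (5S)-3,8-dimethoxy-2-methyl-5-octyl-5,6-dihydro-4H-chromen-4-one, via Michael adduct 8 (not isolated), via cyclohexenone 9 (not isolated)
Conditions: 7 (1.2 equiv), (R)-2-[diphenyl(trimethylsilyloxy)methyl]pyrrolidine (10 mol %), PhCO2H (10 mol %), toluene, 0 °C → rt; then TsOH·H2O (20 mol %), 80 °C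
Reagents that add atoms: none
Why: The secondary amine converts 7 into an (E)-iminium ion, one face of which is blocked by the diphenyl(silyloxy)methyl group, so the C4a methylene of 6 should add to the β-carbon from the open face and set C5 as S under catalyst control (the (R)-catalyst is chosen for this sense); this is the known amine-catalysed asymmetric Michael addition of 1,3-dicarbonyl compounds to enals. After TsOH is added, the enol of the methoxymethyl ketone attacks the aldehyde of 8 (6-(enolendo)-exo-trig aldol, C7–C8) and loss of water gives the 2-methoxyenone 9, the closest precedent being the one-pot Michael/aldol condensation (Robinson-type annulation) of γ-substituted β-keto esters with enals. The enolised ring ketone of 9 then adds to the acetyl carbonyl (6-exo-trig) and a second dehydration closes the 4-pyranone, the classical cyclodehydration of 1,3,5-triketones. Two selectivities are needed: Michael attack through C4a and not through the methoxy-bearing methine C3, which the steric and electronic handicap of that tertiary α-alkoxy carbon should secure; and aldol closure through C8 and not C3, secured because only the C8 adduct can dehydrate into conjugation while the C3 adduct is a reversible dead end. C4a and C3 end up sp2, so C5 is the only stereocentre the step has to control, and it is not acidic under the acidic second stage.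

**Step 4**
Reactants: 10 (5S)-3,8-dimethoxy-2-methyl-5-octyl-5,6-dihydro-4H-chromen-4-one
Product: 11 (5S,8R)-3,8-dimethoxy-2-methyl-5-octyl-5,6,7,8-tetrahydro-4H-chromen-4-one
Conditions: H2 (1 atm), 5% Rh/Al2O3, EtOAc, rt
Reagents that add atoms: none
Why: heterogeneous syn-hydrogenation of the C7=C8 enol ether; the C5 octyl group, held pseudoaxial by peri strain with the C4 carbonyl, shields one face of ring B, so both hydrogens should arrive anti to it and leave the C8 methoxy group cis to octyl (8R), and rhodium on alumina is chosen because it reduces enol ethers with little hydrogenolysis or double-bond migration.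

**Step 5**
Reactants: 11 (5S,8R)-3,8-dimethoxy-2-methyl-5-octyl-5,6,7,8-tetrahydro-4H-chromen-4-one
Product: 13 waltherione K, via ring-opened enaminone 12 (not isolated)
Conditions: MeONH2·HCl, NaOAc, EtOH–H2O, 80 °C (sealed tube)
Reagents that add atoms: O-methylhydroxylamine hydrochloride, CON.Cl
Why: conversion of a 4-pyranone into a 4-pyridone by a primary amino nucleophile (conjugate addition at C2, ring opening to 12, condensation of nitrogen with the C8a carbonyl, loss of water), the same exchange that turns pyranones into 1-hydroxy- and 1-alkyl-4-pyridones; the acetate buffer keeps the medium near neutral so that C8, transiently α to a ketone in 12, should not epimerise, and no new stereocentre arises.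

**Compound list**
1 | methoxyacetone (1-methoxypropan-2-one) | COCC(C)=O | starting material
2 | difluoroboron chelate of 3-methoxypentane-2,4-dione | CC1=C(OC)C(C)=[O+][B-](F)(F)O1 | intermediate
3 | 3-methoxypentane-2,4-dione | CC(=O)C(OC)C(C)=O | intermediate
4 | N,2-dimethoxy-N-methylacetamide | COCC(=O)N(C)OC | starting material
5 | dilithium 1,3-dianion of 3 (dilithium 3-methoxypenta-1,3-diene-2,4-diolate) | [Li+].[Li+].C=C([O-])C(OC)=C(C)[O-] | intermediate
6 | 1,5-dimethoxyheptane-2,4,6-trione | COCC(=O)CC(=O)C(OC)C(C)=O | intermediate
7 | (E)-undec-2-enal | CCCCCCCC/C=C/C=O | starting material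
8 | 1,5-dimethoxy-3-[(3S)-1-oxoundecan-3-yl]heptane-2,4,6-trione (Michael adduct; enolisable centres undefined) | CCCCCCCC[C@@H](CC=O)C(C(=O)COC)C(=O)C(OC)C(C)=O | intermediate
9 | 2-methoxy-1-[(6S)-3-methoxy-6-octyl-2-oxocyclohex-3-en-1-yl]butane-1,3-dione | CCCCCCCC[C@H]1CC=C(OC)C(=O)C1C(=O)C(OC)C(C)=O | intermediate
10 | (5S)-3,8-dimethoxy-2-methyl-5-octyl-5,6-dihydro-4H-chromen-4-one | CCCCCCCC[C@H]1CC=C(OC)c2oc(C)c(OC)c(=O)c12 | intermediate
11 | (5S,8R)-3,8-dimethoxy-2-methyl-5-octyl-5,6,7,8-tetrahydro-4H-chromen-4-one | CCCCCCCC[C@H]1CC[C@@H](OC)c2oc(C)c(OC)c(=O)c12 | intermediate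
12 | (3S,6R)-6-methoxy-2-[2-methoxy-3-(methoxyamino)but-2-enoyl]-3-octylcyclohexan-1-one | CCCCCCCC[C@H]1CC[C@@H](OC)C(=O)C1C(=O)C(OC)=C(C)NOC | intermediate
13 | waltherione K, (5S,8R)-1,3,8-trimethoxy-2-methyl-5-octyl-5,6,7,8-tetrahydroquinolin-4(1H)-one | CCCCCCCC[C@H]1CC[C@@H](OC)c2c1c(=O)c(OC)c(C)n2OC | target

Total step count: 5. Longest linear sequence: 5 steps (1 → 3 → 6 → 10 → 11 → 13).

**Steps most likely to fail**

Step 3. The triketone may react as a Michael donor through the wrong carbon, may tie up the amine catalyst as an enaminone, or may close to the pyranone before ring B has formed, so that the aldehyde is left unreacted. The fallback sets out from 1 and 7 and returns at 10. Claisen condensation of 1 with methyl methoxyacetate (NaH, THF, 0 °C → rt, acylation at the methyl group) should give the symmetrical 1,5-dimethoxypentane-2,4-dione F1, which has a single activated methylene and two equivalent methoxymethyl ketones. The same amine-catalysed Michael/aldol condensation with 7 (same catalyst, PhCO2H, toluene; then TsOH·H2O, 80 °C) should then give (5S)-2-methoxy-6-(methoxyacetyl)-5-octylcyclohex-2-en-1-one F2 with no choice of site. Double deprotonation (LiN(i-Pr)2, 2.2 equiv, THF, −78 °C) to the dilithium dianion F3 and C-acetylation at the methoxymethylene carbon with N-methoxy-N-methylacetamide should lead to 9. TsOH·H2O (toluene, 80 °C) then closes the pyranone to 10.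

Step 5. Ring opening by the weakly basic alkoxyamine may be slow, the sequence may stop at the open-chain stage, and long heating may epimerise C8. The fallback sets out from 11 and returns at 13. NH2OH·HCl, NaOAc, EtOH–H2O, 80 °C should give (5S,8R)-1-hydroxy-3,8-dimethoxy-2-methyl-5-octyl-5,6,7,8-tetrahydroquinolin-4(1H)-one F4; hydroxylamine is the stronger nucleophile and this exchange is the usual entry to 1-hydroxy-4-pyridones. O-Methylation of the N-hydroxy group (MeI, K2CO3, DMF, rt) should then give 13.

Step 4. Facial selectivity may be poor, the dihydro ring may disproportionate to the aromatic chromone, and the C8–O bond may be hydrogenolysed. The fallback sets out from 10 and returns at 11. Aqueous acid (3 M HCl, THF, 50 °C) should hydrolyse the enol ether to the 8-ketone (5S)-3-methoxy-2-methyl-5-octyl-6,7-dihydro-4H-chromene-4,8(5H)-dione F5. Corey–Bakshi–Shibata reduction ((S)-configured B-methyl oxazaborolidine from diphenylprolinol, 10 mol %, BH3·SMe2, THF, −20 °C) should deliver hydride under reagent control, with the pyranone carbon C8a as the large group, to give (5S,8R)-8-hydroxy-3-methoxy-2-methyl-5-octyl-5,6,7,8-tetrahydro-4H-chromen-4-one F6. Methylation (MeI, Ag2O, MeCN, rt) returns to 11.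

**Further compounds**
F1 | step 3 | 1,5-dimethoxypentane-2,4-dione | COCC(=O)CC(=O)COC
F2 | step 3 | (5S)-2-methoxy-6-(methoxyacetyl)-5-octylcyclohex-2-en-1-one | CCCCCCCC[C@H]1CC=C(OC)C(=O)C1C(=O)COC
F3 | step 3 | dilithium dianion of F2 | [Li+].[Li+].CCCCCCCC[C@H]1CC=C(OC)C([O-])=C1C([O-])=COC
F4 | step 5 | (5S,8R)-1-hydroxy-3,8-dimethoxy-2-methyl-5-octyl-5,6,7,8-tetrahydroquinolin-4(1H)-one | CCCCCCCC[C@H]1CC[C@@H](OC)c2c1c(=O)c(OC)c(C)n2O
F5 | step 4 | (5S)-3-methoxy-2-methyl-5-octyl-6,7-dihydro-4H-chromene-4,8(5H)-dione | CCCCCCCC[C@H]1CCC(=O)c2oc(C)c(OC)c(=O)c12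
F6 | step 4 | (5S,8R)-8-hydroxy-3-methoxy-2-methyl-5-octyl-5,6,7,8-tetrahydro-4H-chromen-4-one | CCCCCCCC[C@H]1CC[C@@H](O)c2oc(C)c(OC)c(=O)c12
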